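**Retrosynthetic overview**
1. Target 13 ⇐ global MOM removal ⇐ tris-MOM chalcone 12 ⇐ Claisen–Schmidt condensation of methyl ketone 9 with aldehyde 10 (enone formed last; B ring bought).
2. 9 ⇐ benzylic C4–O hydrogenolysis of the (3R,4R)-epoxide 8 ⇐ Jacobsen epoxidation of 2,2-dimethylchromene 7 (the only stereocentre is set here).
3. 7 ⇐ propargyl-Claisen/oxa-6π cascade of aryl 1,1-dimethylpropargyl ether 4; O-2/O-6 are MOM-capped, so the pyran can only close on O-4 (para to the acyl group).
4. 4 ⇐ phloroacetophenone 1 + 3-chloro-3-methylbut-1-yne 2 (O-4 etherification, then bis-MOM protection).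
5. Ring order: aromatic A ring bought → pyran ring (step 3) → transient oxirane (steps 4–5); the B ring arrives with 10.

Assumption: 1 (anhydrous), 2, 4-(methoxymethoxy)benzaldehyde 10 and (R,R)-Jacobsen catalyst are taken as commercially available; the target's stereocentre is assigned as (3R).

**Step 1**
Reactants: 1 2,4,6-trihydroxyacetophenone; 2 3-chloro-3-methylbut-1-yne
Product: 3 1-[2,6-dihydroxy-4-(2-methylbut-3-yn-2-yloxy)phenyl]ethan-1-one
Conditions: K2CO3 (1.2 equiv), KI, CuI (cat.), acetone, 50 °C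
Reagents that add atoms: 3-chloro-3-methylbut-1-yne (2), C#CC(C)(C)Cl
Why: Cu-assisted propargylic Williamson etherification, in which the 4-OH is the most acidic hydroxyl and the only one not held next to the acetyl group, so one equivalent of base and chloride gives the mono-ether at O-4.

**Step 2**
Reactants: 3 1-[2,6-dihydroxy-4-(2-methylbut-3-yn-2-yloxy)phenyl]ethan-1-one
Product: 4 1-[2,6-bis(methoxymethoxy)-4-(2-methylbut-3-yn-2-yloxy)phenyl]ethan-1-one
Conditions: NaH (2.2 equiv), MOMCl (2.4 equiv), DMF, 0 °C → rt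
Reagents that add atoms: chloromethyl methyl ether (MOMCl), COCCl
Why: Williamson-type O-alkylation (MOM acetal formation), in which NaH breaks the O–H···O=C chelates and the sodium phenoxides are trapped at oxygen by MOMCl, phenol deprotonation outcompeting that of the alkyne or methyl ketone at 2.2 equiv of base.

**Step 3**
Reactants: 4 1-[2,6-bis(methoxymethoxy)-4-(2-methylbut-3-yn-2-yloxy)phenyl]ethan-1-one
Product: 7 1-[5,7-bis(methoxymethoxy)-2,2-dimethyl-2H-chromen-6-yl]ethan-1-one, via ortho-allenylphenol 5 (not isolated), via ortho-quinone methide 6 (not isolated)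
Conditions: PhNEt2, 180 °C
Reagents that add atoms: none
Why: Aromatic propargyl Claisen rearrangement to the equivalent C-3/C-5 positions followed by 1,5-H shift and oxa-6π electrocyclization, and since O-4 is the only free oxygen the chromene oxygen ends up para to the acetyl group.

**Step 4**
Reactants: 7 1-[5,7-bis(methoxymethoxy)-2,2-dimethyl-2H-chromen-6-yl]ethan-1-one
Product: 8 1-[(3R,4R)-3,4-epoxy-5,7-bis(methoxymethoxy)-2,2-dimethyl-3,4-dihydro-2H-chromen-6-yl]ethan-1-one
Conditions: (R,R)-Jacobsen Mn(salen)Cl (5 mol%), mCPBA, NMO, CH2Cl2, −78 °C; cold basic work-up, used crude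
Reagents that add atoms: meta-chloroperoxybenzoic acid (mCPBA), O=C(OO)c1cccc(Cl)c1
Why: Jacobsen–Katsuki epoxidation, for which 2,2-dimethylchromenes are the privileged cis-olefin class, the (R,R)-catalyst delivering oxygen to the face that gives the (3R,4R)-oxirane and so setting C-3 as R, while low temperature and NMO buffering protect the acid-labile benzylic epoxide.

**Step 5**
Reactants: 8 1-[(3R,4R)-3,4-epoxy-5,7-bis(methoxymethoxy)-2,2-dimethyl-3,4-dihydro-2H-chromen-6-yl]ethan-1-one
Product: 9 1-[(3R)-3-hydroxy-5,7-bis(methoxymethoxy)-2,2-dimethyl-3,4-dihydro-2H-chromen-6-yl]ethan-1-one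
Conditions: H2 (1 atm), 10% Pd/C, Et3N (trace), EtOAc, rt
Reagents that add atoms: none
Why: Regioselective Pd-catalysed hydrogenolysis of the benzylic C4–O bond leaves the C3–O bond untouched, so the 3R configuration is kept, and the di-ortho-substituted aryl ketone and the MOM acetals are inert under these neutral conditions.

**Step 6**
Reactants: 9 1-[(3R)-3-hydroxy-5,7-bis(methoxymethoxy)-2,2-dimethyl-3,4-dihydro-2H-chromen-6-yl]ethan-1-one; 10 4-(methoxymethoxy)benzaldehyde
Product: 12 (2E)-1-[(3R)-3-hydroxy-5,7-bis(methoxymethoxy)-2,2-dimethyl-3,4-dihydro-2H-chromen-6-yl]-3-[4-(methoxymethoxy)phenyl]prop-2-en-1-one, via beta-hydroxy ketone 11 (not isolated)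
Conditions: KOH (50% aq.), EtOH, rt, 24 h
Reagents that add atoms: 4-(methoxymethoxy)benzaldehyde (10), COCOc1ccc(C=O)cc1
Why: Claisen–Schmidt condensation (aldol addition then E1cB dehydration) of the methyl ketone enolate with a non-enolizable aldehyde gives the conjugated E-enone, and with all phenols capped no flavanone closure is possible while the non-epimerizable C-3 carbinol is untouched.

**Step 7**
Reactants: 12 (2E)-1-[(3R)-3-hydroxy-5,7-bis(methoxymethoxy)-2,2-dimethyl-3,4-dihydro-2H-chromen-6-yl]-3-[4-(methoxymethoxy)phenyl]prop-2-en-1-one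
Product: 13 (2E)-3-(4-hydroxyphenyl)-1-[(3R)-3,5,7-trihydroxy-2,2-dimethyl-3,4-dihydro-2H-chromen-6-yl]prop-2-en-1-one
Conditions: HCl (ca. 1 M in MeOH), 0 °C → rt, 1–3 h
Reagents that add atoms: none
Why: Acid-catalysed acetal exchange (MOM methanolysis) frees the three phenols under conditions mild and short enough to avoid chalcone-to-flavanone cyclization, and the C-3 carbinol cannot ionize or epimerize here.

**Compound list**
1 | 2,4,6-trihydroxyacetophenone | CC(=O)c1c(O)cc(O)cc1O | starting material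
2 | 3-chloro-3-methylbut-1-yne | C#CC(C)(C)Cl | starting material
3 | 1-[2,6-dihydroxy-4-(2-methylbut-3-yn-2-yloxy)phenyl]ethan-1-one | CC(=O)c1c(O)cc(OC(C)(C)C#C)cc1O | intermediate
4 | 1-[2,6-bis(methoxymethoxy)-4-(2-methylbut-3-yn-2-yloxy)phenyl]ethan-1-one | CC(=O)c1c(OCOC)cc(OC(C)(C)C#C)cc1OCOC | intermediate
5 | ortho-allenylphenol, 1-[4-hydroxy-2,6-bis(methoxymethoxy)-3-(3-methylbuta-1,2-dien-1-yl)phenyl]ethan-1-one (not isolated) | CC(=O)c1c(OCOC)cc(O)c(C=C=C(C)C)c1OCOC | intermediate
6 | ortho-quinone methide, (6Z)-4-acetyl-3,5-bis(methoxymethoxy)-6-(3-methylbut-2-en-1-ylidene)cyclohexa-2,4-dien-1-one (not isolated) | O=C1C=C(OCOC)C(C(C)=O)=C(OCOC)/C1=C/C=C(C)C | intermediate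
7 | 1-[5,7-bis(methoxymethoxy)-2,2-dimethyl-2H-chromen-6-yl]ethan-1-one | CC(=O)c1c(OCOC)cc2OC(C)(C)C=Cc2c1OCOC | intermediate
8 | 1-[(3R,4R)-3,4-epoxy-5,7-bis(methoxymethoxy)-2,2-dimethyl-3,4-dihydro-2H-chromen-6-yl]ethan-1-one | CC(=O)c1c(OCOC)cc2OC(C)(C)[C@@H]3O[C@@H]3c2c1OCOC | intermediate
9 | 1-[(3R)-3-hydroxy-5,7-bis(methoxymethoxy)-2,2-dimethyl-3,4-dihydro-2H-chromen-6-yl]ethan-1-one | CC(=O)c1c(OCOC)cc2OC(C)(C)[C@H](O)Cc2c1OCOC | intermediate
10 | 4-(methoxymethoxy)benzaldehyde | COCOc1ccc(C=O)cc1 | starting material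
11 | beta-hydroxy ketone, 3-hydroxy-1-[(3R)-3-hydroxy-5,7-bis(methoxymethoxy)-2,2-dimethyl-3,4-dihydro-2H-chromen-6-yl]-3-[4-(methoxymethoxy)phenyl]propan-1-one, both carbinol epimers (not isolated) | COCOc1ccc(C(O)CC(=O)c2c(OCOC)cc3OC(C)(C)[C@H](O)Cc3c2OCOC)cc1 | intermediate
12 | (2E)-1-[(3R)-3-hydroxy-5,7-bis(methoxymethoxy)-2,2-dimethyl-3,4-dihydro-2H-chromen-6-yl]-3-[4-(methoxymethoxy)phenyl]prop-2-en-1-one | COCOc1ccc(/C=C/C(=O)c2c(OCOC)cc3OC(C)(C)[C@H](O)Cc3c2OCOC)cc1 | intermediate
13 | (2E)-3-(4-hydroxyphenyl)-1-[(3R)-3,5,7-trihydroxy-2,2-dimethyl-3,4-dihydro-2H-chromen-6-yl]prop-2-en-1-one | CC1(C)Oc2cc(O)c(C(=O)/C=C/c3ccc(O)cc3)c(O)c2C[C@H]1O | target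

**Totals**
Total step count: 7. Longest linear sequence: 7 steps (1 → 13).

**Three steps most likely to fail, with fallbacks**

Step 1 (mono-etherification of an unprotected acylphloroglucinol with a tertiary propargyl chloride; C-alkylation or bis-ether formation may compete). The fallback sets out from 1 and comes back to the route at chromene 7, replacing steps 1–3. TIPSCl/imidazole (DMF, 0 °C) silylates only the unhindered 4-OH to give 1-[2,6-dihydroxy-4-(triisopropylsilyloxy)phenyl]ethan-1-one F1. NaH/MOMCl then caps both ortho hydroxyls to give 1-[2,6-bis(methoxymethoxy)-4-(triisopropylsilyloxy)phenyl]ethan-1-one F2. TBAF (THF) releases the single phenol 1-[4-hydroxy-2,6-bis(methoxymethoxy)phenyl]ethan-1-one F3. This phenol is condensed with 3-methylbut-2-enal (prenal, CC(C)=CC=O; ethylenediammonium diacetate cat., toluene, reflux). Knoevenagel-type C-alkylation at C-3 and loss of water give the same quinone methide 6, which electrocyclizes to 7. The pyran ring is thus made by aldehyde condensation instead of etherification plus Claisen rearrangement, with the same regiocontrol because only O-4 is free.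

Step 4 (the epoxide sits on a phloroglucinol-type ring and its benzylic C4–O bond is extremely acid-labile; ee could also be eroded by the peri 5-OMOM group or by uncatalysed background oxidation). The fallback sets out from chromene 7 and comes back at chromanol 9, replacing steps 4 and 5, and it turns the likely decomposition pathway into the route. Epoxidation without a chiral catalyst (DMDO, acetone, 0 °C) gives rac-(3R*,4R*)-6-acetyl-3,4-epoxy-5,7-bis(methoxymethoxy)-2,2-dimethylchromane F4. A catalytic Lewis acid (InCl3 or ZnI2, THF) triggers Meinwald rearrangement (1,2-hydride shift to the stabilized C-4 cation) to the achiral 6-acetyl-5,7-bis(methoxymethoxy)-2,2-dimethylchroman-3-one F5. Corey–Bakshi–Shibata reduction with (S)-Me-CBS/BH3·SMe2 (THF, −20 °C) then sets the stereocentre by reagent control. The quaternary C-2 is the large group, so the (S)-catalyst should give the (R)-alcohol 9. The hindered di-ortho-substituted aryl ketone is expected to react much more slowly, though this chemoselectivity would need checking.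

Step 7 (the freed 2',6'-dihydroxychalcone can cyclize to flavanones under acid). The fallback sets out from 9 and comes back at the target 13, replacing steps 6 and 7, so that no acid is used once the enone exists. MOM methanolysis of 9 (HCl/MeOH, rt) gives 1-[(3R)-3,5,7-trihydroxy-2,2-dimethyl-3,4-dihydro-2H-chromen-6-yl]ethan-1-one F6. Its polyanion (LiHMDS, 6–7 equiv, THF, −78 °C → rt) is condensed directly with unprotected 4-hydroxybenzaldehyde (O=Cc1ccc(O)cc1). The chalcone stays as its polyphenoxide until a cold dilute-acid quench at 0 °C liberates 13.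

**Further compounds**
F1 | step 1 | 1-[2,6-dihydroxy-4-(triisopropylsilyloxy)phenyl]ethan-1-one | CC(=O)c1c(O)cc(O[Si](C(C)C)(C(C)C)C(C)C)cc1O
F2 | step 1 | 1-[2,6-bis(methoxymethoxy)-4-(triisopropylsilyloxy)phenyl]ethan-1-one | CC(=O)c1c(OCOC)cc(O[Si](C(C)C)(C(C)C)C(C)C)cc1OCOC
F3 | step 1 | 1-[4-hydroxy-2,6-bis(methoxymethoxy)phenyl]ethan-1-one | CC(=O)c1c(OCOC)cc(O)cc1OCOC
F4 | step 4 | rac-(3R*,4R*)-6-acetyl-3,4-epoxy-5,7-bis(methoxymethoxy)-2,2-dimethylchromane (racemate) | CC(=O)c1c(OCOC)cc2OC(C)(C)C3OC3c2c1OCOC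
F5 | step 4 | 6-acetyl-5,7-bis(methoxymethoxy)-2,2-dimethylchroman-3-one | CC(=O)c1c(OCOC)cc2OC(C)(C)C(=O)Cc2c1OCOC
F6 | step 7 | 1-[(3R)-3,5,7-trihydroxy-2,2-dimethyl-3,4-dihydro-2H-chromen-6-yl]ethan-1-one | CC(=O)c1c(O)cc2OC(C)(C)[C@H](O)Cc2c1O
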